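in all of them: substrate 20 mM
- birch: reagent 60 mM; capture agent 0.40 mM; the very flask that is asked about, followed so far
- flask: reagent 60.0 mM; capture agent 0.400 mM; time 20 h

birch run (percent of the substrate charged)

| time / h | target / % | side product / % |
|---|---|---|
| 0.500 | 0.1 | 0.6 |
| 1.50 | 0.4 | 3.6 |
| 3.00 | 4.3 | 9.7 |
| 4.00 | 4.6 | 14.3 |
| 6.00 | 9.4 | 20.5 |
| 8.00 | 12.6 | 26.0 |
| 10.0 | 15.3 | 29.8 |

(each reading ± 0.5 percentage points)

* how much target the flask holds at 20 h, in percent of the substrate charged
* how much side product the flask holds at 20 h, in percent of the substrate charged
* how much isomer of the product the flask holds at 20 h, in percent of the substrate charged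
* concentration of reagent at 20 h, in mM



**Early rise.** At early times the side product in this flask speeds up: it gains 3 percentage points in the hour from 0.500 h to 1.50 h, but 4.6 points in the hour from 3.00 h to 4.00 h. Then it slows. The reagent is charged at 3.00 times the substrate, so you may try freezing it and reading the slowing as a pseudo-first-order fade.

**Fading factor.** Take steps of 2.00 h. From 6.00 h to 8.00 h the flask gains 5.5 points, then 3.8 points, and 0.691 is the fading factor, the gain of one step over the gain of the step before. Frozen, the gains form a geometric series. It ends at a ceiling of 38.3% and stands at 37.0% at 20 h.

**Second way.** One step earlier the gains are 6.2 points and 5.5 points, so the factor is 0.887. That gives a ceiling of 69.2% and 48.2% at 20 h, well above the first answer. This window cheats through scatter: its factor is very sensitive to the reading at 6.00 h, which enters both gains with opposite signs, and that reading moved up by one 0.5 points turns 0.887 into 0.746. You keep 0.691, from the later readings, as a rough reading, since each reading carries 0.5 points. It gives no number for the isomer, which no reading shows.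

**The forecast.** The forecast says 25% target, 42% side product, 3% isomer and 45 mM reagent, holding that “the loss looks first order in substrate, with reagent in excess”, and its side product stands above my 37.0%.

**The result.** The flask gives 17.6% target, 35.6% side product, 23.6% isomer and 47.5 mM reagent, so the side product lies a little under my 37.0%.

    substrate + reagent → open intermediate + released group (k = 2.20 L mol⁻¹ h⁻¹)
    open intermediate ⇌ target (K = 0.800, k = 0.100 h⁻¹)
    open intermediate ⇌ isomer of the product (K = 96.0, k = 0.0490 h⁻¹)
    open intermediate + capture agent → trapped intermediate (k = 7.00 L mol⁻¹ h⁻¹)
    substrate + released group → side product (k = 18.0 L mol⁻¹ h⁻¹)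

**Not at rest.** The factor left 1.3 points of side product to come after 20 h. By 200 h the flask has gained 0.90 points, reaching 36.5%, while its reagent stays at 78.8% of its charge. The rest of the flask is still moving: over the same stretch target falls to 0.699%, isomer climbs to 60.3%, and the open intermediate drops from 20.3% to 0.824%.

**Next reading.** Read this same flask at 12 h, one step after 10.0 h: the factor adds 2.6 points and gives 32.4%. The flask then holds 31.8%.

The earlier runs and the new flask are simulated from invented constants.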